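**The question.** I want to know what holds most of the substrate at the end of ash, oak and maple, and how much single product maple ends with.

| flask | substrate | reagent | capture agent | remark | time |
|---|---|---|---|---|---|
| north-east | 0.10 M | 0.038 M | 0.010 M | run made earlier |  |
| north | 0.10 M | 0.092 M | 0.010 M | run made earlier |  |
| ash | 0.10 M | 0.120 M | 0.0100 M |  | 30 min |
| oak | 0.10 M | 0.0800 M | 0.0100 M |  | 30 min |
| maple | 0.10 M | 0.0500 M | 0.0100 M |  | 30 min |

| run | time / min | single product / % | double product / % | substrate / % |
|---|---|---|---|---|
| north-east | 4.00 | 25.0 | 0.9 | 65.3 |
| north-east | 8.00 | 24.3 | 0 | 66.6 |
| north-east | 10.0 | 21.8 | 0 | 66.3 |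
| north-east | 15.0 | 23.1 | 0.1 | 63.8 |
| north-east | 20.0 | 23.2 | 1.6 | 66.5 |
| north | 1.50 | 50.8 | 1.7 | 32.4 |
| north | 3.00 | 47.3 | 3.1 | 30.5 |
| north | 5.00 | 46.7 | 2.5 | 29.4 |
| north | 8.00 | 44.8 | 0.4 | 29.7 |
| north | 12.0 | 45.5 | 0.8 | 30.8 |
| north | 20.0 | 43.4 | 0.3 | 32.4 |

(readings scatter by 1 percentage point)

1. which of these holds the largest part of the substrate at the end of ash (double product / tris adduct / substrate / single product)
2. which of these holds the largest part of the substrate at the end of oak (double product / tris adduct / substrate / single product)
3. which of these holds the largest part of the substrate at the end of maple (double product / tris adduct / substrate / single product)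
4. amount of single product at the end of maple, in percent of the substrate charged

- on the list of suspects stand: reagent + single product -> double product + by-product; reagent + double product -> tris adduct + by-product; substrate + reagent -> single product + by-product; double product <-> isomer of the product; single product + capture agent -> trapped intermediate

**Fastest rung.** In north the substrate reads 32.4% at 1.50 min and 32.4% at 20.0 min. In north-east it averages 65.7% from 4.00 min on. Within the scatter, then, the substrate's turnover ends before the first reading of each run with substrate still present, and I count the reagent as the limiting reagent.

**Next rung.** Over the same minutes in north, single product falls from 50.8% to 43.4% while the substrate stands. I read this as capture, and the capture agent charged equals 10.0% of the substrate.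

**Slowest rung.** In north, single product reads 44.8% at 8.00 min and 43.4% at 20.0 min, against a scatter of 1 percentage point per reading, so I count turnovers rather than minutes.

**Counting turnovers.** My yield on reagent is the substrate turned per reagent charged. It is 0.903 in north-east, at 0.380 equivalents. North's substrate averages 30.9%, which gives 0.751 at 0.920 equivalents. The yield thus drops by 0.280, and this fall per equivalent of reagent is what I carry.

As an estimate, I charge the remaining reagent at two per tris adduct, although the suspects also hold double product and its isomer at one each, and I subtract the capture agent. My estimate for maple is 56.5% substrate and 30.2% single product. For oak it is 37.2% and 44.2%, for ash 19.2% and 51.2%. So I put substrate above single product in maple, and single product above substrate in oak and ash.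

**The forecast.** It holds that “the plateaus are set by stoichiometry”. It names single product for ash, single product for oak and substrate for maple, with 30.5% single product in maple, between 27.5% and 33.5%. My own maple amount is a little less than that.

**The result.** The flasks give single product for ash, single product for oak and substrate for maple, with 29.4% single product in maple. The three choices stand as forecast, and the maple amount lies inside the forecast's range.

    reagent + single product → double product + by-product (k = 0.450 L mol⁻¹ s⁻¹)
    reagent + double product → tris adduct + by-product (k = 3.80 L mol⁻¹ s⁻¹)
    substrate + reagent → single product + by-product (k = 1.30 L mol⁻¹ s⁻¹)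
    double product ⇌ isomer of the product (K = 8.10, k = 0.00490 s⁻¹)
    single product + capture agent → trapped intermediate (k = 0.150 L mol⁻¹ s⁻¹)

**Reagent's split.** Maple turns 0.877 substrate per reagent charged. Single product takes reagent with 0.35 of the substrate's rate constant, while double product takes it with a constant of 3.8 L mol⁻¹ s⁻¹, larger than either, and maple holds 0.295% double product against 1.74% tris adduct.

**A neighbour.** Maple with 0.25 M substrate has 0.200 equivalents, outside the span of the two runs. Going from maple's yield with the carried fall, which was read at 0.10 M substrate, gives 0.961, so my estimate is 80.8% substrate left. That neighbour ends with 80.8% substrate and 14.5% single product.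

The data were generated by integration with made-up constants; the scatter is artificial.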